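**Plan**

- Retrosynthesis: the C2 carbinol and the C12 ketone go back to a C2 ketone and a furfurylic CH2. The C1–C16 bond of the seven-membered ring is cut to a C2-ketone enolate and a 16-bromofuran. The oxygens at C2, C7, C18/C19 and the furan are removed to reach (–)-kolavenol. Finally C4–C5 and C9–C10 are cut and the C19 and C20 methyl groups returned to C4 and C10, which gives geranylgeranyl diphosphate.
- Forward order: the C20 chain is activated as its diphosphate; rings B and A arise together in the enzymatic step; then the furan, then the lactone ring (C19–O), and last the seven-membered ring (C1–C16).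
- Stereochemistry: C5, C8, C9 and C10 come from the cyclase; C7 from hydride delivery to a 7-ketone on the open β face; C1 from the reach of the β-oriented C11–C12 tether; C2 from axial hydride delivery to the C2 ketone.
- Enabling feature: ring A (C5–C10) and ring B (C1–C5 plus C10) form a trans-decalin with C19 on C5 and C20 on C9 on one face, H10 on the other, C17 equatorial on C8 and a C3=C4 alkene. This is the neo-clerodane pattern that a kolavenyl diphosphate synthase writes into the all-E polyene in one operation.

Key step: step 3

Numbering and faces: clerodane numbering is used throughout, also for the acyclic precursor; α is the face of C19 and C20, β the face of H10 and of the C11 chain.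
Assumption: the furan oxygen of annonene is taken to come from O2; the balance of step 5 is the same if the C15 oxygen of kolavenol is the one retained.
Assumption: the hydroxylase of step 7 is taken to deliver the equatorial 7β-alcohol; the 7α-epimer would converge on the same ketone in step 8.

**Route**

Step 1
Reactants: 1 (2E,6E,10E)-geranylgeraniol
Product: 2 (2E,6E,10E)-geranylgeranyl bromide
Conditions: PBr3 (0.4 equiv), Et2O, −10 °C
Reagents that add atoms: phosphorus tribromide, BrP(Br)Br
Why: Nucleophilic substitution of the primary allylic alcohol through its bromophosphite at low temperature should give the bromide without allylic transposition or loss of E geometry, as is routine for prenyl-type alcohols.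

Step 2
Reactants: 2 geranylgeranyl bromide; 3 tris(tetrabutylammonium) hydrogen diphosphate
Product: 4 (E,E,E)-geranylgeranyl diphosphate (handled as the ammonium salt, drawn as the free acid)
Conditions: MeCN, rt; then Dowex 50WX8 (NH4+ form), aq. NH4HCO3/iPrOH; cellulose chromatography
Reagents that add atoms: tris(tetrabutylammonium) hydrogen diphosphate 3, CCCC[N+](CCCC)(CCCC)CCCC.CCCC[N+](CCCC)(CCCC)CCCC.CCCC[N+](CCCC)(CCCC)CCCC.OP(=O)([O-])OP(=O)([O-])[O-]
Why: SN2 displacement of the primary allylic bromide by the lipophilic diphosphate salt in a dipolar aprotic solvent is the standard allylic diphosphorylation and should leave the four alkenes untouched.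

Step 3
Reactants: 4 (E,E,E)-geranylgeranyl diphosphate
Product: 5 (–)-kolavenyl diphosphate [(5R,8R,9S,10R)-neo-cleroda-3,13E-dien-15-yl diphosphate]
Conditions: recombinant kolavenyl diphosphate synthase (class 2 diterpene cyclase of Salvia divinorum, expressed in E. coli), MgCl2, HEPES pH 7.5, DTT, 10% glycerol, 30 °C
Reagents that add atoms: none
Why: The aspartic acid of the DxDD motif protonates C3 of the terminal alkene; the C5=C10 alkene attacks C4 (6-endo-trig, closing ring B through C4–C5) and the C8=C9 alkene attacks C10 (6-endo-trig, closing ring A through C9–C10) in a chair–chair fold, which gives the labda-13-en-8-yl cation. Four antiperiplanar suprafacial 1,2-shifts follow (H from C9 to C8, CH3 from C10 to C9, H from C5 to C10, CH3 from C4 to C5), and loss of a C3 proton leaves the C3=C4 alkene. The closest known reaction type is this very one: the native proton-initiated cation–olefin bicyclisation that kolavenyl diphosphate synthases carry out on this substrate. C8 (R) is fixed by the face on which the hydride arrives, C9 (S) and C5 (R) by the faces of the two methyl migrations and C10 (R) by the hydride from C5, each anti to the group that departs, so all four follow from the single enantiomeric fold that the active-site contour imposes on the achiral polyene. The step needs one prochiral fold, completion of all four shifts before quenching and deprotonation at C3 only; the all-E geometry of 4 supplies the trans ring fusion, the pocket and the position of its base supply the rest, and the diphosphate stays bound as a spectator.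

Step 4
Reactants: 5 (–)-kolavenyl diphosphate
Product: 6 (–)-kolavenol
Conditions: calf intestinal alkaline phosphatase, MgCl2, Tris·HCl pH 8.5, 37 °C; hexane extraction
Reagents that add atoms: none
Why: Enzymatic phosphate ester hydrolysis cleaves only P–O bonds, so the allylic C15–O bond and the 13E alkene should survive, whereas acid hydrolysis would ionise the allylic system.

Step 5
Reactants: 6 (–)-kolavenol
Product: 9 hautriwaic acid (15,16-epoxy-19-hydroxy-neo-cleroda-3,13(16),14-trien-18-oic acid), via annonene 7 (not isolated), via hardwickiic acid 8 (not isolated)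
Conditions: yeast microsomes holding annonene synthase, hardwickiic acid synthase and hautriwaic acid synthase (Salvia splendens P450 monooxygenases) and a P450 reductase; NADP+ (cat.), glucose, glucose dehydrogenase, air, K2HPO4/KH2PO4 buffer pH 7.5, 30 °C
Reagents that add atoms: dioxygen, O=O
Why: Each of the three P450 monooxygenases performs its native hydrogen-abstraction/oxygen-rebound oxidation on its native substrate in the biosynthetic order (closure of C15–O–C16 to the furan, oxidation of the C18 methyl to the acid, hydroxylation of the C19 methyl), and no stereocentre is created.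

Step 6
Reactants: 9 hautriwaic acid
Product: 10 15,16-epoxy-neo-cleroda-3,13(16),14-trien-18,19-olide
Conditions: PPTS (cat.), toluene, 4 Å MS, 60 °C
Reagents that add atoms: none
Why: Acid-catalysed lactonisation (intramolecular Fischer esterification) of the γ-hydroxy acid should be easy because the C19 carbinol on C5 and the carboxyl on the neighbouring sp2 C4 are held within bonding distance, and no stereocentre is touched.

Step 7
Reactants: 10 15,16-epoxy-neo-cleroda-3,13(16),14-trien-18,19-olide
Product: 11 7β-hydroxy-15,16-epoxy-neo-cleroda-3,13(16),14-trien-18,19-olide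
Conditions: P450BM3 (CYP102A1) variant picked from an active-site mutant panel (E. coli lysate), NADP+ (cat.), glucose, glucose dehydrogenase, air, K2HPO4/KH2PO4 buffer pH 8.0, 5% DMSO, 25 °C
Reagents that add atoms: dioxygen, O=O
Why: Proposed new method: the ferryl oxo species of an engineered P450BM3 variant should abstract a hydrogen atom from the unactivated C7 methylene of ring A and return OH by rebound with retention at the exposed equatorial C–H, the binding pose being selected by mutant screening so that the furan, the deactivated allylic C2 and the furfurylic C12 stay away from the haem; the closest known reaction type is the hydroxylation of ring methylenes of terpenoid lactones such as sclareolide by P450BM3 variants.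

Step 8
Reactants: 11 7β-hydroxy lactone
Product: 12 7-oxo-15,16-epoxy-neo-cleroda-3,13(16),14-trien-18,19-olide
Conditions: Dess–Martin periodinane, CH2Cl2, 0 °C to rt
Reagents that add atoms: none
Why: Dess–Martin oxidation of the secondary alcohol is neutral, should leave furan, enoate and lactone alone, and erases the C7 configuration so that either epimer from step 7 converges.

Step 9
Reactants: 12 7-oxo lactone
Product: 13 7α-hydroxy-15,16-epoxy-neo-cleroda-3,13(16),14-trien-18,19-olide
Conditions: NaBH4, MeOH/THF, −20 °C
Reagents that add atoms: none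
Why: In this borohydride ketone reduction the α-axial approach to C7 is blocked by the syn-axial C19 methylene and C20 methyl, so hydride should arrive from the β face and set the axial 7α-alcohol (7R), as in the reduction of 11-oxo steroids, while the conjugated lactone is not reduced at low temperature.

Step 10
Reactants: 13 7α-hydroxy lactone
Product: 14 7α-acetoxy-15,16-epoxy-neo-cleroda-3,13(16),14-trien-18,19-olide
Conditions: Ac2O, DMAP, pyridine, 40 °C
Reagents that add atoms: acetic anhydride, CC(=O)OC(C)=O
Why: DMAP-catalysed acylation with excess anhydride should overcome the hindrance of the axial alcohol flanked by C19 and C20, and no other hydroxyl group is present.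

Step 11
Reactants: 14 7α-acetoxy lactone
Product: 15 7α-acetoxy-16-bromo-15,16-epoxy-neo-cleroda-3,13(16),14-trien-18,19-olide
Conditions: NBS (1.05 equiv), CHCl3, 0 °C to rt, dark
Reagents that add atoms: N-bromosuccinimide, O=C1CCC(=O)N1Br
Why: Electrophilic aromatic bromination of the 3-alkylfuran should occur at the α-carbon next to the alkyl-bearing carbon (C16), the regiochemistry known for β-substituted furans of neo-clerodanes, because C12 is still sp3 and the alkyl group stabilises the σ-complex.

Step 12
Reactants: 15 16-bromo lactone
Product: 16 7α-acetoxy-16-bromo-2-oxo-15,16-epoxy-neo-cleroda-3,13(16),14-trien-18,19-olide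
Conditions: CrO3, 3,5-dimethylpyrazole, CH2Cl2, −20 °C
Reagents that add atoms: chromium trioxide, O=[Cr](=O)=O
Why: Allylic oxidation with the hexavalent chromium–pyrazole complex should turn C2, the only allylic methylene of the conjugated lactone (C5 is quaternary), into the ketone as in furyl-substituted bicyclic enoate lactones of the fraxinellone type, the bromine lowering the electron density of the furan towards the oxidant.

Step 13
Reactants: 16 16-bromo-2-oxo lactone
Product: 17 7α-acetoxy-2-oxo-1β,16-cyclo-15,16-epoxy-neo-cleroda-3,13(16),14-trien-18,19-olide (new C1–C16 bond, H1 α; seven-membered ring C1–C10–C9–C11–C12–C13–C16)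
Conditions: Pd2(dba)3 (5 mol%), XPhos (12 mol%), K3PO4, toluene (0.01 M), 90 °C
Reagents that add atoms: none
Why: Intramolecular Buchwald–Hartwig-type α-arylation of the ketone should join C1, the only enolisable carbon, to C16 after oxidative addition of the bromofuran to zerovalent palladium and so close the seven-membered ring, the equatorial 1β bond (1R) being the only one the β-oriented C11–C12 tether can reach and also the thermodynamic epimer of this enolisable centre.

Step 14
Reactants: 17 cyclised 2-ketone
Product: 19 7α-acetoxy-2,12-dioxo-1β,16-cyclo-15,16-epoxy-neo-cleroda-3,13(16),14-trien-18,19-olide, via furfuryl alcohol 18 (not isolated)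
Conditions: DDQ (2.5 equiv), THF/H2O (10:1), 0 °C to rt
Reagents that add atoms: water, O
Why: DDQ should abstract hydride from the C12 methylene, whose cation is stabilised through C13=C16 by the furan oxygen, water traps it and a second equivalent oxidises the furfuryl alcohol to the ketone (the side-chain oxidation known for 3-alkylindoles), while C1–H is deactivated by the adjacent carbonyl and the 3-acylfuran formed resists further oxidation.

Step 15
Reactants: 19 2,12-diketone
Product: 20 target, (1S,2S,5S,7R,8S,9R,10R)-7α-acetoxy-2α-hydroxy-12-oxo-1β,16-cyclo-15,16-epoxy-neo-cleroda-3,13(16),14-trien-18,19-olide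
Conditions: NaBH4 (1 equiv), CeCl3·7H2O, MeOH/CH2Cl2, −78 °C
Reagents that add atoms: none
Why: Luche reduction should add hydride 1,2 to the strongly electrophilic enedione carbonyl C2 in preference to the vinylogous-ester-like furyl ketone C12, the acetate and the lactone, and axial delivery from the β face (anti to the axial C19 bridge, as in 4-en-3-one steroids) sets the pseudo-equatorial 2α-alcohol (2S).

**Compound list**

1 | (2E,6E,10E)-geranylgeraniol | CC(C)=CCC/C(C)=C/CC/C(C)=C/CC/C(C)=C/CO | starting material
2 | (2E,6E,10E)-geranylgeranyl bromide | CC(C)=CCC/C(C)=C/CC/C(C)=C/CC/C(C)=C/CBr | intermediate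
3 | tris(tetrabutylammonium) hydrogen diphosphate | CCCC[N+](CCCC)(CCCC)CCCC.CCCC[N+](CCCC)(CCCC)CCCC.CCCC[N+](CCCC)(CCCC)CCCC.OP(=O)([O-])OP(=O)([O-])[O-] | starting material
4 | (E,E,E)-geranylgeranyl diphosphate | CC(C)=CCC/C(C)=C/CC/C(C)=C/CC/C(C)=C/COP(=O)(O)OP(=O)(O)O | intermediate
5 | (–)-kolavenyl diphosphate | C1C[C@@]2(C)C(C)=CCC[C@@H]2[C@@](C)(CC/C(C)=C/COP(=O)(O)OP(=O)(O)O)[C@@H]1C | intermediate
6 | (–)-kolavenol | C1C[C@@]2(C)C(C)=CCC[C@@H]2[C@@](C)(CC/C(C)=C/CO)[C@@H]1C | intermediate
7 | annonene (15,16-epoxy-neo-cleroda-3,13(16),14-triene) | C1C[C@@]2(C)C(C)=CCC[C@@H]2[C@@](C)(CCc3ccoc3)[C@@H]1C | intermediate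
8 | hardwickiic acid | C1C[C@@]2(C)C(C(=O)O)=CCC[C@@H]2[C@@](C)(CCc3ccoc3)[C@@H]1C | intermediate
9 | hautriwaic acid | C1C[C@@]2(CO)C(C(=O)O)=CCC[C@@H]2[C@@](C)(CCc3ccoc3)[C@@H]1C | intermediate
10 | 15,16-epoxy-neo-cleroda-3,13(16),14-trien-18,19-olide | C1C[C@@]23COC(=O)C2=CCC[C@@H]3[C@@](C)(CCc4ccoc4)[C@@H]1C | intermediate
11 | 7β-hydroxy-15,16-epoxy-neo-cleroda-3,13(16),14-trien-18,19-olide | O[C@H]1C[C@@]23COC(=O)C2=CCC[C@@H]3[C@@](C)(CCc4ccoc4)[C@@H]1C | intermediate
12 | 7-oxo-15,16-epoxy-neo-cleroda-3,13(16),14-trien-18,19-olide | O=C1C[C@@]23COC(=O)C2=CCC[C@@H]3[C@@](C)(CCc4ccoc4)[C@@H]1C | intermediate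
13 | 7α-hydroxy-15,16-epoxy-neo-cleroda-3,13(16),14-trien-18,19-olide | O[C@@H]1C[C@@]23COC(=O)C2=CCC[C@@H]3[C@@](C)(CCc4ccoc4)[C@@H]1C | intermediate
14 | 7α-acetoxy-15,16-epoxy-neo-cleroda-3,13(16),14-trien-18,19-olide | CC(=O)O[C@@H]1C[C@@]23COC(=O)C2=CCC[C@@H]3[C@@](C)(CCc4ccoc4)[C@@H]1C | intermediate
15 | 7α-acetoxy-16-bromo-15,16-epoxy-neo-cleroda-3,13(16),14-trien-18,19-olide | CC(=O)O[C@@H]1C[C@@]23COC(=O)C2=CCC[C@@H]3[C@@](C)(CCc4c(Br)occ4)[C@@H]1C | intermediate
16 | 7α-acetoxy-16-bromo-2-oxo-15,16-epoxy-neo-cleroda-3,13(16),14-trien-18,19-olide | CC(=O)O[C@@H]1C[C@@]23COC(=O)C2=CC(=O)C[C@@H]3[C@@](C)(CCc4c(Br)occ4)[C@@H]1C | intermediate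
17 | 7α-acetoxy-2-oxo-1β,16-cyclo-15,16-epoxy-neo-cleroda-3,13(16),14-trien-18,19-olide | CC(=O)O[C@@H]1C[C@@]23COC(=O)C2=CC(=O)[C@H]2c4occc4CC[C@@](C)([C@@H]1C)[C@@H]23 | intermediate
18 | (12ξ)-7α-acetoxy-12-hydroxy-2-oxo-1β,16-cyclo-15,16-epoxy-neo-cleroda-3,13(16),14-trien-18,19-olide | CC(=O)O[C@@H]1C[C@@]23COC(=O)C2=CC(=O)[C@H]2c4occc4C(O)C[C@@](C)([C@@H]1C)[C@@H]23 | intermediate
19 | 7α-acetoxy-2,12-dioxo-1β,16-cyclo-15,16-epoxy-neo-cleroda-3,13(16),14-trien-18,19-olide | CC(=O)O[C@@H]1C[C@@]23COC(=O)C2=CC(=O)[C@H]2c4occc4C(=O)C[C@@](C)([C@@H]1C)[C@@H]23 | intermediate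
20 | 7α-acetoxy-2α-hydroxy-12-oxo-1β,16-cyclo-15,16-epoxy-neo-cleroda-3,13(16),14-trien-18,19-olide | CC(=O)O[C@@H]1C[C@@]23COC(=O)C2=C[C@H](O)[C@H]2c4occc4C(=O)C[C@@](C)([C@@H]1C)[C@@H]23 | target

**Step count and risks**

Total steps: 15. Longest linear sequence: 15 steps (1 to 20).

Steps most likely to fail:

1. Step 7 (Proposed new method). The hydroxylase may oxidise the wrong site (allylic C2, furfurylic C12 or the furan ring) or not turn the substrate over at all. The fallback uses known chemistry, sets out from 9 and returns at 12. Esterification of 9 with TMSCHN2 gives methyl hautriwaate F1. NOCl in pyridine at −30 °C converts its C19 carbinol into the 19-nitrite ester F2. Barton nitrite photolysis (350 nm, benzene) lets the C19 alkoxy radical abstract the syn-axial H7α through a six-membered transition state. NO recombination and tautomerisation then give the 7-oxime F3. Deoximation with aqueous TiCl3/NH4OAc gives the 7-oxo hydroxy ester F4, and PPTS in toluene lactonises it to 12. Loss of formaldehyde from the alkoxy radical and abstraction of H1α are the side paths to be watched in this sequence.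

2. Step 14. Hydride abstraction may go astray: dehydrogenation through the C2 enol towards C1/C10, oxidation of the electron-rich furan ring, or proton loss from the C12 cation to a vinylfuran. The fallback sets out from 15 and returns at 19; it moves the C12 oxidation ahead of ring closure and removes DDQ. Excess CrO3·3,5-dimethylpyrazole at 0 °C oxidises both the allylic C2 and the furfurylic C12 of 15 to give the 16-bromo-2,12-diketone F5. The Pd2(dba)3/XPhos/K3PO4 arylation then closes C1–C16 (the 2-bromo-3-acylfuran is activated for oxidative addition) and gives 19 directly.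

3. Step 12. The oxidant may degrade the bromofuran or attack C12 competitively, and hydrogen abstraction next to the electron-poor alkene may be slow. The fallback sets out from 15 and returns at 16; it replaces C–H abstraction by enolate chemistry. Soft enolisation of the conjugated lactone (TBSOTf, Et3N, CH2Cl2, −78 to 0 °C) removes a C2 proton and gives the silyl dienol ether F6. Vinylogous Rubottom oxidation with DMDO at −78 °C places oxygen on the unhindered γ-carbon C2 and gives the 2-hydroxy lactone F7 as a mixture of C2 epimers. Dess–Martin oxidation of F7 gives 16.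

Further compounds
F1 | step 7 | methyl hautriwaate | C1C[C@@]2(CO)C(C(=O)OC)=CCC[C@@H]2[C@@](C)(CCc3ccoc3)[C@@H]1C
F2 | step 7 | methyl hautriwaate 19-nitrite | C1C[C@@]2(CON=O)C(C(=O)OC)=CCC[C@@H]2[C@@](C)(CCc3ccoc3)[C@@H]1C
F3 | step 7 | methyl 7-(hydroxyimino)hautriwaate | ON=C1C[C@@]2(CO)C(C(=O)OC)=CCC[C@@H]2[C@@](C)(CCc3ccoc3)[C@@H]1C
F4 | step 7 | methyl 7-oxohautriwaate | O=C1C[C@@]2(CO)C(C(=O)OC)=CCC[C@@H]2[C@@](C)(CCc3ccoc3)[C@@H]1C
F5 | step 14 | 7α-acetoxy-16-bromo-2,12-dioxo-15,16-epoxy-neo-cleroda-3,13(16),14-trien-18,19-olide | CC(=O)O[C@@H]1C[C@@]23COC(=O)C2=CC(=O)C[C@@H]3[C@@](C)(CC(=O)c4c(Br)occ4)[C@@H]1C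
F6 | step 12 | 18-O-tert-butyldimethylsilyl dienol ether of 15 (2,4(18)-diene) | CC(=O)O[C@@H]1C[C@@]23COC(O[Si](C)(C)C(C)(C)C)=C2C=CC[C@@H]3[C@@](C)(CCc4c(Br)occ4)[C@@H]1C
F7 | step 12 | (2ξ)-7α-acetoxy-16-bromo-2-hydroxy-15,16-epoxy-neo-cleroda-3,13(16),14-trien-18,19-olide | CC(=O)O[C@@H]1C[C@@]23COC(=O)C2=CC(O)C[C@@H]3[C@@](C)(CCc4c(Br)occ4)[C@@H]1C
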